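## Analysis of the target

The target 24 is a 4-methoxy-5-methylcoumarin bonded through its C3 to C1 of an iridoid-type 1,4a,5,6,7,7a-hexahydrocyclopenta[c]pyran. Locants C1, O2, C3, C4, C4a, C5, C6, C7, C7a are used for this bicycle throughout, also in earlier intermediates. C3 carries a 3-methylbutanoyl group, and C4 and C7 each carry a methyl group. The dihydropyran contains the enol ether O2–C3=C4, which is also the α-alkoxy enone of the acyl group. C1 is an acetal-like carbon between O2 and the nucleophilic C3 of the coumarin, so this bond can ionise or reopen under acid.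

The four stereocentres are 1R, 4aS, 7S, 7aR. The ring fusion is cis, the 7-methyl group is trans to C1 (on the face of H4a and H7a), and the coumarin on C1 is trans to C7 on the convex face. The bicycle therefore has the configuration of cis,trans-nepetalactone 13.

Three things make the synthesis hard:
- H7a is cis to H4a but trans to H7, so no single syn hydrogenation of a C7=C7a alkene can set the whole triad.
- C1 and C3 are both at the aldehyde oxidation level and must be told apart.
- The acyl group sits on the oxygen-bearing carbon of an acid-sensitive enol ether, and the coumarin 4-oxygen is ambident in the final methylation.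

The strategy rests on one structural feature. The cyclopentane C4a–C5–C6–C7–C7a, with one carbon (C1) on C7a, a methyl on C7 and the branched three-carbon unit (C4, its methyl, C3) on C4a, is (S)-limonene 1 after cleavage of its ring alkene and reclosure between the aldehyde α-carbon and the methyl ketone. C4a then comes from the chiral pool.

## Retrosynthetic reasoning

**24 ⇒ 23.** The methyl–oxygen bond of the 4-methoxy group is cut last. The free 4-hydroxycoumarin is the nucleophile needed for the C1 bond, and methylation afterwards touches no stereocentre.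

**23 ⇒ 20 + 22.** The C1–C3(coumarin) bond is cut, leaving a C1 oxocarbenium ion (from methyl acetal 20) and the vinylogous acid 22. This is the most convergent cut, and attack on the convex face of the cis-fused bicycle, anti to the C7a–C7 bond, should give the required 1R centre. The forward step must ionise C1 without destroying the enol ether.

**22 ⇒ 21.** The coumarin pyranone is opened at C2: acetophenone 21 supplies the ring and C3/C4, and a carbonate supplies C2.

**20 ⇒ 16 + 18 (18 from 17).** The bond between C3 and the acyl carbon is cut. C3 is the α-carbon of a cyclic enol ether and can be metalated directly, so the acyl group comes in one step from Weinreb amide 18, made from acid chloride 17. This requires C1 to be masked as a base-stable acetal, hence the methyl acetal in 16.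

**16 ⇒ 15 ⇒ 13.** The C1 acetal is traced to the lactone carbonyl of 13 through anomeric acetate 15. Passing through the lactone, and not through a 1,5-dialdehyde, solves two problems:
- C1 (acid level) and C3 (aldehyde level) are chemically distinct, so the enol ether can only form as C3=C4.
- C7a is α to a carbonyl inside a ring, where the cis-fused isomer is the thermodynamic one.

**13 ⇒ 12 ⇒ 11 ⇒ 10.** The O2–C1 bond is cut (enol lactonisation of formyl acid 11, released from tert-butyl ester 10). Lactone 13 is reached by epimerisation at C7a of trans-fused lactone 12. The forward step must cyclise, then invert one centre.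

**10 ⇒ 9 ⇒ 8.** The two C–H bonds at C7 and C7a are cut. Reagents approach a C7=C7a alkene from the face away from the C4a side chain, which would put the 7-methyl on the wrong face. The hydrogen must therefore be delivered from the side-chain face, by the side-chain hydroxyl of 8. This sets C7 correctly and leaves C7a for the later epimerisation. Oxidation of 9 then gives aldehyde 10.

**8 ⇒ 7 ⇒ 6 ⇒ 5.** The C3–O bond is cut (anti-Markovnikov hydroboration of the isopropenyl group of 7). The tert-butyl ester is traced to acid 6 and to the aldehyde of 5. C1 is raised to the acid level early so that no later differentiation of two alcohols is needed.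

**5 ⇒ 4 ⇒ 3.** The C7–C7a bond of enal 5 is cut (aldol condensation of keto aldehyde 4), and 4 is reconnected between its two carbonyl carbons to diol 3. This is where the cyclopentane is recognised as a contracted limonene ring. The forward step needs only aldol chemoselectivity.

**3 ⇒ 2 ⇒ 1.** The two C–O bonds of the diol are traced through epoxide 2 to the ring alkene of (S)-limonene 1, which is more nucleophilic than the isopropenyl group.

## Alternatives that were turned down

**Alternative 1: carbocycle by Pauson–Khand reaction, ring oxygen inserted later.**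
- Disconnection: C4a–C7a, C3–C4 and C1–C3, so that a 1,6-enyne (methyl alkyne, E-aryl alkene) and CO close the cyclopentane and a cyclopentenone.
- Forward key step: a cobalt-mediated [2+2+1] cycloaddition gives bicyclic enone A1, which already carries the methoxycoumarin on C1.
- For it: it is convergent and makes three C–C bonds and two rings at once. The coumarin enters early as its methyl ether, so neither the Lewis-acid arylation nor the ambident O-methylation of the chosen route is needed. On these points it is stronger.
- Against it: a 1,2-disubstituted alkene bearing an electron-poor heteroaryl group is a poor Pauson–Khand partner. In A1 the oxygen O2 is still missing and C4a is still sp2. Oxygen insertion next to a conjugated enone has to compete with epoxidation and with migration of the wrong carbon. The lactone so formed must then be turned into an acylated enol ether with the alkene moved to C3=C4 and H4a set cis to H7a.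
- Comparison: the short carbon assembly is paid for by a long, unsecured heteroatom endgame. The chosen route keeps C4a fixed from the start and ends on known iridoid lactone and lactol chemistry.

**Alternative 2: organocatalytic nitro-Michael/enamine-Michael cascade.**
- Disconnection: C6–C7 and C4a–C7a, then O2–C1.
- Forward key step: a prolinol silyl ether catalyst activates a β-methyl enal as its iminium ion; a nitronate adds, and the resulting enamine closes onto a tethered α-methyl enone. After hydrolysis this gives nitro lactol A2, whose acyl group is masked as a dioxolane.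
- For it: three ring stereocentres are set catalytically from achiral materials, and the C3 acyl unit and the C1 lactol are in place at once. No directed hydrogenation and no enol ether lithiation are needed. On step economy of the core it is stronger.
- Against it: the 4a,7a-cis and 7,7a-trans pattern is not the one such cascades give by default, and C7a is epimerisable α to the aldehyde. The nitro group at C6 must be removed by a sluggish radical denitration of a secondary nitroalkane. The cyclisation precursor, with its masked 1,2-diketone, is itself a multistep problem.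
- Comparison: the chosen route takes C4a from limonene, where it cannot be wrong, and sets C7 and C7a by two well-understood events.

**Alternative 3: oxa-Michael/Dieckmann cascade forming pyran and coumarin together.**
- Disconnection: O2–C1 and the coumarin C3–C4 bond.
- Forward key step: a lithium amide base forms the enolate of a side-chain 1,2-diketone; its oxygen adds to an aryl enoate at C1, and the ester enolate so formed attacks the neighbouring methyl benzoate. The product A3 is the same compound as 23.
- For it: it closes two rings in one operation, sets C1 under thermodynamic control, and needs neither an oxocarbenium arylation nor a metalated enol ether. On those points it is stronger.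
- Against it: the precursor must already contain the cyclopentane with C4a, C7 and C7a set, plus a 1,2-diketone chain and an aryl acrylate. The aryl ester is an activated acylating agent that the base or the diketone enolate can attack before the conjugate addition. A3 still needs the same final O-methylation.
- Comparison: the stereochemical problem of the cyclopentane is only moved into the precursor. The chosen route answers that problem directly and reaches the same compound.

Key step: step 3

Assumption: stereocentres that are destroyed or re-formed later are carried as mixtures and left open in the SMILES. These are C1/C2 of epoxide 2, the side-chain carbon C4 of 8–11, and the acetal carbon C1 of 14–16, 19 and 20.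

## Route

Step 1
Reactants: 1 (S)-limonene [(4S)-1-methyl-4-(prop-1-en-2-yl)cyclohex-1-ene]
Product: 2 (4S)-limonene 1,2-oxide [(4S)-1-methyl-4-(prop-1-en-2-yl)-7-oxabicyclo[4.1.0]heptane; cis/trans mixture]
Conditions: mCPBA (1.0 equiv), NaHCO3, CH2Cl2, 0 °C
Reagents that add atoms: 3-chloroperoxybenzoic acid (mCPBA), OOC(=O)c1cccc(Cl)c1
Why: Prilezhaev epoxidation; the trisubstituted ring alkene is more nucleophilic than the 1,1-disubstituted isopropenyl group, so one equivalent of peracid should react there, and the epoxide diastereomers need not be separated because both centres are lost in step 3.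

Step 2
Reactants: 2 (4S)-limonene 1,2-oxide
Product: 3 (1R,2R,4S)-limonene-1,2-diol [(1R,2R,4S)-1-methyl-4-(prop-1-en-2-yl)cyclohexane-1,2-diol]
Conditions: H2SO4 (1% aq.), THF, 0 °C
Reagents that add atoms: water, O
Why: Acid-catalysed epoxide hydrolysis with trans-diaxial (Fürst–Plattner) opening should funnel both epoxides mainly to the trans-diol, and the cold dilute acid leaves the isopropenyl group alone; any minor diol isomer converges in step 3.

Step 3
Reactants: 3 (1R,2R,4S)-limonene-1,2-diol
Product: 5 (5R)-2-methyl-5-(prop-1-en-2-yl)cyclopent-1-ene-1-carbaldehyde, via keto aldehyde 4 (not isolated)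
Conditions: NaIO4 (1.3 equiv), THF/H2O, 0 °C → rt; extractive work-up; then piperidine (0.1 equiv), AcOH (0.1 equiv), benzene, reflux (Dean–Stark)
Reagents that add atoms: none
Why: Periodate forms a cyclic ester with the vicinal diol and fragments it (Malaprade cleavage), so the tertiary carbinol becomes the methyl ketone and the secondary one the aldehyde of 4, i.e. the C1–C2 bond of the limonene ring is cut. Piperidinium acetate then condenses with the unhindered aldehyde to its enamine, whose α-carbon adds to the acid-activated ketone carbonyl and forms the C7–C7a bond in a 5-(enolexo)-exo-trig closure of the cyclopentane; loss of water through the iminium ion gives the conjugated enal. The closest known reaction type is the amine-salt intramolecular aldol condensation of 1,6-keto aldehydes. The selectivity needed is chemoselectivity: attack of the ketone α-carbon on the aldehyde, which hydroxide bases favour and which leads to an isomeric acetylcyclopentene, must be suppressed, and the secondary amine secures this because only the aldehyde forms an enamine at a useful rate. No stereocentre is created, since both aldol carbons end sp2. The limonene stereocentre (the future C4a) is β to the aldehyde in 4 and on the non-enolisable α′ side of the enal in 5, so it should survive unchanged.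

Step 4
Reactants: 5 (5R)-2-methyl-5-(prop-1-en-2-yl)cyclopent-1-ene-1-carbaldehyde
Product: 6 (5R)-2-methyl-5-(prop-1-en-2-yl)cyclopent-1-ene-1-carboxylic acid
Conditions: NaClO2, NaH2PO4, 2-methyl-2-butene, t-BuOH/H2O, 0 °C → rt
Reagents that add atoms: sodium chlorite, [Na+].[O-]Cl=O
Why: Pinnick (Lindgren–Kraus) oxidation converts the enal into the acid without touching the alkenes, the scavenger removing hypochlorite; C1 is thereby set apart from C3 for the rest of the route.

Step 5
Reactants: 6 (5R)-2-methyl-5-(prop-1-en-2-yl)cyclopent-1-ene-1-carboxylic acid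
Product: 7 tert-butyl (5R)-2-methyl-5-(prop-1-en-2-yl)cyclopent-1-ene-1-carboxylate
Conditions: Me2NCH(Ot-Bu)2 (4 equiv), toluene, 80 °C
Reagents that add atoms: N,N-dimethylformamide di-tert-butyl acetal, CN(C)C(OC(C)(C)C)OC(C)(C)C
Why: O-alkylation of the carboxylic acid by the amide acetal under neutral conditions suits the hindered, acid-sensitive substrate; the tert-butyl ester cannot lactonise with the hydroxyl made in step 6 and is removed by acid in step 9 without a separate operation.

Step 6
Reactants: 7 tert-butyl (5R)-2-methyl-5-(prop-1-en-2-yl)cyclopent-1-ene-1-carboxylate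
Product: 8 tert-butyl (5R)-5-[(2RS)-1-hydroxypropan-2-yl]-2-methylcyclopent-1-ene-1-carboxylate
Conditions: 9-borabicyclo[3.3.1]nonane (9-BBN, 1.3 equiv), THF, 0 °C → rt; then NaOH (aq.), H2O2, 0 °C
Reagents that add atoms: hydrogen peroxide, OO
Why: Brown hydroboration–oxidation; 9-BBN adds anti-Markovnikov to the 1,1-disubstituted alkene and ignores the tetrasubstituted conjugated one and the ester, giving the C3 hydroxyl; the new centre at C4 is uncontrolled and irrelevant because C4 becomes sp2 in step 9.

Step 7
Reactants: 8 tert-butyl (5R)-5-[(2RS)-1-hydroxypropan-2-yl]-2-methylcyclopent-1-ene-1-carboxylate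
Product: 9 tert-butyl (1S,2R,5S)-2-[(2RS)-1-hydroxypropan-2-yl]-5-methylcyclopentane-1-carboxylate
Conditions: [Ir(cod)(PCy3)(py)]PF6 (10 mol%), H2 (50 bar), CH2Cl2, rt
Reagents that add atoms: none
Why: Hydroxyl-directed homogeneous hydrogenation (Crabtree/Stork type); the side-chain hydroxyl binds the cationic iridium and holds it on the face of the C4a substituent, whereas the ester carbonyl lies in the alkene plane and gives no facial bias, so both hydrogens should add syn to the side chain; this places the 7-methyl trans to the side chain (final 7S) and leaves the ester on C7a provisionally trans to it.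

Step 8
Reactants: 9 tert-butyl (1S,2R,5S)-2-[(2RS)-1-hydroxypropan-2-yl]-5-methylcyclopentane-1-carboxylate
Product: 10 tert-butyl (1S,2S,5R)-2-methyl-5-[(2RS)-1-oxopropan-2-yl]cyclopentane-1-carboxylate
Conditions: Dess–Martin periodinane, NaHCO3, CH2Cl2, 0 °C → rt
Reagents that add atoms: none
Why: Dess–Martin oxidation of the primary alcohol brings C3 to the aldehyde level under buffered, non-epimerising conditions; C4 is already a mixture and the ring centres are not affected.

Step 9
Reactants: 10 tert-butyl (1S,2S,5R)-2-methyl-5-[(2RS)-1-oxopropan-2-yl]cyclopentane-1-carboxylate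
Product: 13 cis,trans-nepetalactone [(4aS,7S,7aR)-4,7-dimethyl-5,6,7,7a-tetrahydrocyclopenta[c]pyran-1(4aH)-one], via formyl acid 11 (not isolated), via trans-fused lactone 12 (not isolated)
Conditions: TsOH·H2O (0.2 equiv), toluene, reflux (Dean–Stark); then DBU (1.5 equiv), reflux
Reagents that add atoms: none
Why: Acidolysis of the tert-butyl ester frees the δ-formyl acid, which cyclodehydrates through its hydroxy-lactone form to the enol lactone (the enol ether can only form as C3=C4 because C1 is the acyl carbon), and both C4 epimers converge; DBU then equilibrates C7a through the lactone enolate, and the cis-fused lactone with the 7-methyl trans to the carbonyl is expected to be the thermodynamic epimer, which sets 7aR.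

Step 10
Reactants: 13 cis,trans-nepetalactone
Product: 15 (1RS,4aS,7S,7aR)-4,7-dimethyl-1,4a,5,6,7,7a-hexahydrocyclopenta[c]pyran-1-yl acetate, via aluminium hemiacetal 14 (not isolated)
Conditions: i-Bu2AlH (1.1 equiv), CH2Cl2, −78 °C; then pyridine, DMAP, Ac2O, −78 → −20 °C
Reagents that add atoms: acetic anhydride, CC(=O)OC(C)=O
Why: Reductive acetylation of a lactone (hydride addition at −78 °C, then O-acylation of the aluminium hemiacetal in the same flask) gives the anomeric acetate without exposing the lactol or the enol ether to acid; the new centre at C1 is uncontrolled and is re-formed in step 15.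

Step 11
Reactants: 15 (1RS,4aS,7S,7aR)-4,7-dimethyl-1,4a,5,6,7,7a-hexahydrocyclopenta[c]pyran-1-yl acetate
Product: 16 (1RS,4aS,7S,7aR)-1-methoxy-4,7-dimethyl-1,4a,5,6,7,7a-hexahydrocyclopenta[c]pyran
Conditions: Me3SiOMe (2 equiv), Me3SiOTf (5 mol%), CH2Cl2, −78 °C; Et3N quench
Reagents that add atoms: methoxytrimethylsilane, CO[Si](C)(C)C
Why: Silyl-triflate-catalysed exchange of the anomeric acetate for methoxide through the C1 oxocarbenium ion runs without a Brønsted acid or free methanol, so addition of methanol across the enol ether is avoided; the methyl acetal is stable to the organolithium used in step 13.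

Step 12
Reactants: 17 3-methylbutanoyl chloride
Product: 18 N-methoxy-N,3-dimethylbutanamide
Conditions: MeNHOMe·HCl, K2CO3, CH2Cl2/H2O, 0 °C → rt
Reagents that add atoms: N,O-dimethylhydroxylamine hydrochloride, CNOC.Cl
Why: Schotten–Baumann acylation of the hydroxylamine gives the Weinreb amide, which stops acylation of an organolithium at the ketone stage.

Step 13
Reactants: 16 (1RS,4aS,7S,7aR)-1-methoxy-4,7-dimethyl-1,4a,5,6,7,7a-hexahydrocyclopenta[c]pyran; 18 N-methoxy-N,3-dimethylbutanamide
Product: 20 1-[(1RS,4aS,7S,7aR)-1-methoxy-4,7-dimethyl-1,4a,5,6,7,7a-hexahydrocyclopenta[c]pyran-3-yl]-3-methylbutan-1-one, via vinyllithium 19 (not isolated)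
Conditions: t-BuLi (1.3 equiv), THF, −78 → 0 °C; then 18, −78 °C → rt; aq. NH4Cl
Reagents that add atoms: none
Why: α-Lithiation of a cyclic enol ether (as for dihydropyran) is favoured by oxygen coordination and the acidity of the vinylic O–C–H, and the vinyllithium adds once to the Weinreb amide through a chelated tetrahedral intermediate, giving the α-alkoxy enone; no stereocentre is involved.

Step 14
Reactants: 21 1-(2-hydroxy-6-methylphenyl)ethan-1-one
Product: 22 4-hydroxy-5-methyl-2H-chromen-2-one
Conditions: NaH (3 equiv), (EtO)2CO, toluene, reflux; then aq. HCl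
Reagents that add atoms: diethyl carbonate, CCOC(=O)OCC
Why: Claisen-type C-acylation of the ketone enolate by the carbonate, followed by lactonisation onto the phenoxide, is the standard route from 2-hydroxyacetophenones to 4-hydroxycoumarins.

Step 15
Reactants: 20 1-[(1RS,4aS,7S,7aR)-1-methoxy-4,7-dimethyl-1,4a,5,6,7,7a-hexahydrocyclopenta[c]pyran-3-yl]-3-methylbutan-1-one; 22 4-hydroxy-5-methyl-2H-chromen-2-one
Product: 23 3-[(1R,4aS,7S,7aR)-4,7-dimethyl-3-(3-methylbutanoyl)-1,4a,5,6,7,7a-hexahydrocyclopenta[c]pyran-1-yl]-4-hydroxy-5-methyl-2H-chromen-2-one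
Conditions: BF3·OEt2 (0.3 equiv), 4 Å molecular sieves, CH2Cl2/MeCN, −40 → 0 °C
Reagents that add atoms: none
Why: The Lewis acid ionises the methyl acetal to the C1 oxocarbenium ion, which is attacked by C3 of the vinylogous acid (a C-glycosylation-like Friedel–Crafts alkylation; any O-linked acetal re-ionises and funnels to the C-adduct); attack on the convex face, anti to the C7a–C7 bond, should give the 1R centre, which is also the more stable epimer.

Step 16
Reactants: 23 3-[(1R,4aS,7S,7aR)-4,7-dimethyl-3-(3-methylbutanoyl)-1,4a,5,6,7,7a-hexahydrocyclopenta[c]pyran-1-yl]-4-hydroxy-5-methyl-2H-chromen-2-one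
Product: 24 3-[(1R,4aS,7S,7aR)-4,7-dimethyl-3-(3-methylbutanoyl)-1,4a,5,6,7,7a-hexahydrocyclopenta[c]pyran-1-yl]-4-methoxy-5-methyl-2H-chromen-2-one
Conditions: Me2SO4 (1.5 equiv), K2CO3, acetone, rt
Reagents that add atoms: dimethyl sulfate, COS(=O)(=O)OC
Why: Williamson-type O-methylation of the coumarin enolate with a hard methylating agent should favour the 4-methoxycoumarin over the 2-methoxychromone and over C-methylation; the mild base leaves the four stereocentres untouched.

## Compound list

1 | (S)-limonene, (4S)-1-methyl-4-(prop-1-en-2-yl)cyclohex-1-ene | CC1=CC[C@H](CC1)C(C)=C | starting material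
2 | (4S)-limonene 1,2-oxide, (4S)-1-methyl-4-(prop-1-en-2-yl)-7-oxabicyclo[4.1.0]heptane (cis/trans mixture) | CC12CC[C@@H](CC1O2)C(C)=C | intermediate
3 | (1R,2R,4S)-limonene-1,2-diol, (1R,2R,4S)-1-methyl-4-(prop-1-en-2-yl)cyclohexane-1,2-diol | C[C@@]1(O)CC[C@@H](C[C@H]1O)C(C)=C | intermediate
4 | (3S)-6-oxo-3-(prop-1-en-2-yl)heptanal | O=CC[C@H](CCC(C)=O)C(C)=C | intermediate
5 | (5R)-2-methyl-5-(prop-1-en-2-yl)cyclopent-1-ene-1-carbaldehyde | O=CC1=C(C)CC[C@@H]1C(C)=C | intermediate
6 | (5R)-2-methyl-5-(prop-1-en-2-yl)cyclopent-1-ene-1-carboxylic acid | OC(=O)C1=C(C)CC[C@@H]1C(C)=C | intermediate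
7 | tert-butyl (5R)-2-methyl-5-(prop-1-en-2-yl)cyclopent-1-ene-1-carboxylate | CC(C)(C)OC(=O)C1=C(C)CC[C@@H]1C(C)=C | intermediate
8 | tert-butyl (5R)-5-[(2RS)-1-hydroxypropan-2-yl]-2-methylcyclopent-1-ene-1-carboxylate | CC(C)(C)OC(=O)C1=C(C)CC[C@@H]1C(C)CO | intermediate
9 | tert-butyl (1S,2R,5S)-2-[(2RS)-1-hydroxypropan-2-yl]-5-methylcyclopentane-1-carboxylate | CC(CO)[C@H]1CC[C@H](C)[C@@H]1C(=O)OC(C)(C)C | intermediate
10 | tert-butyl (1S,2S,5R)-2-methyl-5-[(2RS)-1-oxopropan-2-yl]cyclopentane-1-carboxylate | CC(C=O)[C@H]1CC[C@H](C)[C@@H]1C(=O)OC(C)(C)C | intermediate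
11 | (1S,2S,5R)-2-methyl-5-[(2RS)-1-oxopropan-2-yl]cyclopentane-1-carboxylic acid | CC(C=O)[C@H]1CC[C@H](C)[C@@H]1C(O)=O | intermediate
12 | trans,cis-nepetalactone, (4aS,7S,7aS)-4,7-dimethyl-5,6,7,7a-tetrahydrocyclopenta[c]pyran-1(4aH)-one | O=C1OC=C(C)[C@H]2CC[C@H](C)[C@H]12 | intermediate
13 | cis,trans-nepetalactone, (4aS,7S,7aR)-4,7-dimethyl-5,6,7,7a-tetrahydrocyclopenta[c]pyran-1(4aH)-one | O=C1OC=C(C)[C@H]2CC[C@H](C)[C@@H]12 | intermediate
14 | diisobutyl{[(1RS,4aS,7S,7aR)-4,7-dimethyl-1,4a,5,6,7,7a-hexahydrocyclopenta[c]pyran-1-yl]oxy}alumane (aluminium hemiacetal) | CC(C)C[Al](CC(C)C)OC1OC=C(C)[C@H]2CC[C@H](C)[C@@H]12 | intermediate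
15 | (1RS,4aS,7S,7aR)-4,7-dimethyl-1,4a,5,6,7,7a-hexahydrocyclopenta[c]pyran-1-yl acetate | CC(=O)OC1OC=C(C)[C@H]2CC[C@H](C)[C@@H]12 | intermediate
16 | (1RS,4aS,7S,7aR)-1-methoxy-4,7-dimethyl-1,4a,5,6,7,7a-hexahydrocyclopenta[c]pyran | COC1OC=C(C)[C@H]2CC[C@H](C)[C@@H]12 | intermediate
17 | 3-methylbutanoyl chloride | CC(C)CC(Cl)=O | starting material
18 | N-methoxy-N,3-dimethylbutanamide | CC(C)CC(=O)N(C)OC | intermediate
19 | [(1RS,4aS,7S,7aR)-1-methoxy-4,7-dimethyl-1,4a,5,6,7,7a-hexahydrocyclopenta[c]pyran-3-yl]lithium | COC1OC([Li])=C(C)[C@H]2CC[C@H](C)[C@@H]12 | intermediate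
20 | 1-[(1RS,4aS,7S,7aR)-1-methoxy-4,7-dimethyl-1,4a,5,6,7,7a-hexahydrocyclopenta[c]pyran-3-yl]-3-methylbutan-1-one | COC1OC(C(=O)CC(C)C)=C(C)[C@H]2CC[C@H](C)[C@@H]12 | intermediate
21 | 1-(2-hydroxy-6-methylphenyl)ethan-1-one | CC(=O)c1c(C)cccc1O | starting material
22 | 4-hydroxy-5-methyl-2H-chromen-2-one | Cc1cccc2oc(=O)cc(O)c12 | intermediate
23 | 3-[(1R,4aS,7S,7aR)-4,7-dimethyl-3-(3-methylbutanoyl)-1,4a,5,6,7,7a-hexahydrocyclopenta[c]pyran-1-yl]-4-hydroxy-5-methyl-2H-chromen-2-one | Oc1c([C@@H]2OC(C(=O)CC(C)C)=C(C)[C@H]3CC[C@H](C)[C@H]32)c(=O)oc2cccc(C)c12 | intermediate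
24 | 3-[(1R,4aS,7S,7aR)-4,7-dimethyl-3-(3-methylbutanoyl)-1,4a,5,6,7,7a-hexahydrocyclopenta[c]pyran-1-yl]-4-methoxy-5-methyl-2H-chromen-2-one | COc1c([C@@H]2OC(C(=O)CC(C)C)=C(C)[C@H]3CC[C@H](C)[C@H]32)c(=O)oc2cccc(C)c12 | target

## Step count and least certain steps

Total step count: 16. Longest linear sequence: 14 steps (steps 1–11, 13, 15 and 16); steps 12 and 14 are one-step side branches.

**Step 3 (key step).** The most likely failure is loss of chemoselectivity in the hot amine-salt stage: enolisation of the ketone towards the aldehyde, which leads to the acetylcyclopentene isomer, together with oligomerisation of the keto aldehyde. Fallback, setting out from 4 and returning at 5: addition and elimination are separated. Isolated 4 is cyclised at room temperature with catalytic L-proline in DMSO, where only the aldehyde enamine is available as the nucleophile. This should give the aldol (1RS,2RS,5S)-2-hydroxy-2-methyl-5-(prop-1-en-2-yl)cyclopentane-1-carbaldehyde F1, which is then dehydrated in a separate cold step (MsCl, Et3N, or catalytic TsOH) to 5.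

**Step 7.** The alkene is tetrasubstituted and conjugated to the ester, so it may bind the metal too weakly. The result would be no turnover and catalyst deactivation, or reduction from the open face with loss of the C7 configuration. Fallback, setting out from 5 and returning at 13: the hydrogenation is moved to the alcohol oxidation level, where the alkene is electron-rich and the side-chain hydroxyl is the only free donor.
- Luche reduction of 5 (NaBH4, CeCl3·7H2O, MeOH, 0 °C) gives [(5R)-2-methyl-5-(prop-1-en-2-yl)cyclopent-1-en-1-yl]methanol F2.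
- Silylation (t-BuPh2SiCl, imidazole, CH2Cl2) gives tert-butyl{[(5R)-2-methyl-5-(prop-1-en-2-yl)cyclopent-1-en-1-yl]methoxy}diphenylsilane F3.
- Hydroboration–oxidation as in step 6 gives (2RS)-2-[(1R)-2-({[tert-butyl(diphenyl)silyl]oxy}methyl)-3-methylcyclopent-2-en-1-yl]propan-1-ol F4.
- Hydrogenation with [Ir(cod)(PCy3)(py)]PF6 in CH2Cl2 gives (2RS)-2-[(1R,2S,3S)-2-({[tert-butyl(diphenyl)silyl]oxy}methyl)-3-methylcyclopentyl]propan-1-ol F5.
- Dess–Martin oxidation gives (2RS)-2-[(1S,2S,3S)-2-({[tert-butyl(diphenyl)silyl]oxy}methyl)-3-methylcyclopentyl]propanal F6.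
- Acetalisation (HC(OMe)3, MeOH, pyridinium tosylate) gives tert-butyl({(1S,2S,5S)-2-[(2RS)-1,1-dimethoxypropan-2-yl]-5-methylcyclopentyl}methoxy)diphenylsilane F7.
- Desilylation with Bu4NF gives {(1S,2S,5S)-2-[(2RS)-1,1-dimethoxypropan-2-yl]-5-methylcyclopentyl}methanol F8.
- Buffered oxidation (TEMPO, NaOCl cat., NaClO2, pH 6.7) gives (1S,2R,5S)-2-[(2RS)-1,1-dimethoxypropan-2-yl]-5-methylcyclopentane-1-carboxylic acid F9.
- F9 is cyclised and epimerised under the conditions of step 9 to 13.

**Step 13.** Metalation of a β,β-disubstituted enol ether may be slow, and the base may instead remove an allylic proton (4-methyl or H4a), so that acylation occurs at the wrong carbon or not at all. Fallback, setting out from 16 and returning at 20: the C3 carbanion is replaced by a C3 electrophile made regiospecifically from a lactone.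
- Oxidation of the enol ether of 16 with pyridinium chlorochromate, [C5H5NH][CrO3Cl], gives (1RS,4RS,4aS,7S,7aR)-1-methoxy-4,7-dimethyl-4,4a,5,6,7,7a-hexahydrocyclopenta[c]pyran-3(1H)-one F10.
- Enolisation and O-phosphorylation (KN(SiMe3)2, (PhO)2P(O)Cl, THF, −78 °C) gives (1RS,4aS,7S,7aR)-1-methoxy-4,7-dimethyl-1,4a,5,6,7,7a-hexahydrocyclopenta[c]pyran-3-yl diphenyl phosphate F11.
- Carbonylative cross-coupling of F11 (Pd(PPh3)4 cat., CO 1 atm, i-BuZnBr, THF) gives 20.

**Step 15.** Ionisation at C1 may be slow because O2 sits on an electron-poor enone carbon, and forcing it can cause O-alkylation of the coumarin. The acid can also reopen the product by retro-oxa-Michael reaction through the alkylidene chromandione, eroding C1 and C7a. Fallback, setting out from 20 and returning at 23: the bond is made by condensation, not by ionisation. Mild hydrolysis of the acetal (AcOH/H2O/THF) gives the lactol 1-[(1RS,4aS,7S,7aR)-1-hydroxy-4,7-dimethyl-1,4a,5,6,7,7a-hexahydrocyclopenta[c]pyran-3-yl]-3-methylbutan-1-one F12. Its open aldehyde form undergoes Knoevenagel condensation with 22 under ethylenediammonium diacetate at room temperature, and the side-chain enol oxygen then closes by oxa-Michael addition under thermodynamic control to 23.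

**Step 16.** The 4-oxygen is flanked by the 5-methyl group and the bulky C3 substituent, so site selectivity may be poor. Methylation could go to the lactone carbonyl oxygen (the 2-methoxychromone isomer) or, to a lesser extent, to C3. Fallback, setting out from 22 and 20 and returning at 24: the methyl ether is made before the coupling, where the isomers are small and easy to separate. Methylation of 22 (Me2SO4, K2CO3, acetone) gives 4-methoxy-5-methyl-2H-chromen-2-one F13. F13 is then alkylated at C3 by the oxocarbenium ion from 20 (Me3SiOTf, CH2Cl2, −40 → 0 °C, Friedel–Crafts type) to give 24 directly.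

## Further compounds

F1 | step 3 | (1RS,2RS,5S)-2-hydroxy-2-methyl-5-(prop-1-en-2-yl)cyclopentane-1-carbaldehyde | O=CC1C(C)(O)CC[C@@H]1C(C)=C
F2 | step 7 | [(5R)-2-methyl-5-(prop-1-en-2-yl)cyclopent-1-en-1-yl]methanol | OCC1=C(C)CC[C@@H]1C(C)=C
F3 | step 7 | tert-butyl{[(5R)-2-methyl-5-(prop-1-en-2-yl)cyclopent-1-en-1-yl]methoxy}diphenylsilane | CC(C)(C)[Si](OCC1=C(C)CC[C@@H]1C(C)=C)(c1ccccc1)c1ccccc1
F4 | step 7 | (2RS)-2-[(1R)-2-({[tert-butyl(diphenyl)silyl]oxy}methyl)-3-methylcyclopent-2-en-1-yl]propan-1-ol | CC(C)(C)[Si](OCC1=C(C)CC[C@@H]1C(C)CO)(c1ccccc1)c1ccccc1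
F5 | step 7 | (2RS)-2-[(1R,2S,3S)-2-({[tert-butyl(diphenyl)silyl]oxy}methyl)-3-methylcyclopentyl]propan-1-ol | CC(CO)[C@H]1CC[C@H](C)[C@@H]1CO[Si](c1ccccc1)(c1ccccc1)C(C)(C)C
F6 | step 7 | (2RS)-2-[(1S,2S,3S)-2-({[tert-butyl(diphenyl)silyl]oxy}methyl)-3-methylcyclopentyl]propanal | CC(C=O)[C@H]1CC[C@H](C)[C@@H]1CO[Si](c1ccccc1)(c1ccccc1)C(C)(C)C
F7 | step 7 | tert-butyl({(1S,2S,5S)-2-[(2RS)-1,1-dimethoxypropan-2-yl]-5-methylcyclopentyl}methoxy)diphenylsilane | COC(OC)C(C)[C@H]1CC[C@H](C)[C@@H]1CO[Si](c1ccccc1)(c1ccccc1)C(C)(C)C
F8 | step 7 | {(1S,2S,5S)-2-[(2RS)-1,1-dimethoxypropan-2-yl]-5-methylcyclopentyl}methanol | COC(OC)C(C)[C@H]1CC[C@H](C)[C@@H]1CO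
F9 | step 7 | (1S,2R,5S)-2-[(2RS)-1,1-dimethoxypropan-2-yl]-5-methylcyclopentane-1-carboxylic acid | COC(OC)C(C)[C@H]1CC[C@H](C)[C@@H]1C(O)=O
F10 | step 13 | (1RS,4RS,4aS,7S,7aR)-1-methoxy-4,7-dimethyl-4,4a,5,6,7,7a-hexahydrocyclopenta[c]pyran-3(1H)-one | COC1OC(=O)C(C)[C@H]2CC[C@H](C)[C@@H]12
F11 | step 13 | (1RS,4aS,7S,7aR)-1-methoxy-4,7-dimethyl-1,4a,5,6,7,7a-hexahydrocyclopenta[c]pyran-3-yl diphenyl phosphate | COC1OC(OP(=O)(Oc3ccccc3)Oc3ccccc3)=C(C)[C@H]2CC[C@H](C)[C@@H]12
F12 | step 15 | 1-[(1RS,4aS,7S,7aR)-1-hydroxy-4,7-dimethyl-1,4a,5,6,7,7a-hexahydrocyclopenta[c]pyran-3-yl]-3-methylbutan-1-one | OC1OC(C(=O)CC(C)C)=C(C)[C@H]2CC[C@H](C)[C@@H]12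
F13 | step 16 | 4-methoxy-5-methyl-2H-chromen-2-one | COc1cc(=O)oc2cccc(C)c12
A1 | alternative 1 | 3-(3,6-dimethyl-2-oxo-1,2,4,5,6,6a-hexahydropentalen-1-yl)-4-methoxy-5-methyl-2H-chromen-2-one, configured as in the SMILES | COc1c([C@@H]2C(=O)C(C)=C3CC[C@H](C)[C@H]32)c(=O)oc2cccc(C)c12
A2 | alternative 2 | 4,7-dimethyl-3-[2-(2-methylpropyl)-1,3-dioxolan-2-yl]-6-nitro-1,4a,5,6,7,7a-hexahydrocyclopenta[c]pyran-1-ol, ring centres C4a, C7 and C7a as in the SMILES | OC1OC(C2(CC(C)C)OCCO2)=C(C)[C@H]2CC([N+](=O)[O-])[C@H](C)[C@H]21
A3 | alternative 3 | 3-[(1R,4aS,7S,7aR)-4,7-dimethyl-3-(3-methylbutanoyl)-1,4a,5,6,7,7a-hexahydrocyclopenta[c]pyran-1-yl]-4-hydroxy-5-methyl-2H-chromen-2-one (identical with 23) | Oc1c([C@@H]2OC(C(=O)CC(C)C)=C(C)[C@H]3CC[C@H](C)[C@H]32)c(=O)oc2cccc(C)c12
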